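## Retrosynthetic overview

1. Target 21 ⇐ Nef reaction of macrocyclic nitroalkane 19; the C14 ketone is carried as a nitro group.
2. 19 ⇐ palladium π-allyl ring closure (C13–C14) of nitro lactone carbonate 18; the nitronate serves as the acyl-anion equivalent, replacing the usual ring-closing metathesis or allyl-chromium closure.
3. cis-Lactone (C1, C2, C15) ⇐ syn-selective nitromethane conjugate addition to γ-alkoxy enoate 11, lactonisation, trans α-methylation.
4. C2/C3 ⇐ Brown (Z)-γ-alkoxyallylboration of oxolane aldehyde 9, then acrylate cross-metathesis; oxolane (C4/C7) ⇐ perrhenate oxidative cyclisation of dienol 7.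
5. C7/C8 and the E-C11=C12 alkene ⇐ (R)-citronellal. Ring order: oxolane, then lactone, then the 14-membered carbocycle.

Numbering: cembrane numbering. C1 is the ring CH bearing the lactone CH(CH3) (C15; C16 is the lactone C=O, C17 its methyl); C2 is the lactone O–CH; C3 is CHOH; C4 and C7 are the oxolane carbons; C8 is CH(CH3); C11=C12 is the alkene; C14 is the ketone.

Assumption: 3-(methoxymethoxy)prop-1-ene, (+)-Ipc2BOMe and 2-methylallylmagnesium chloride are bought; 19 is carried as a mixture of C14 epimers because C14 becomes the ketone carbon.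

## Route

Step 1
Reactants: 1 (R)-citronellal
Product: 3 (2S,3R)-3,7-dimethyl-2-[(phenylamino)oxy]oct-6-en-1-ol, via aminoxy aldehyde 2 (not isolated)
Conditions: D-proline (20 mol%), PhNO, CHCl3, 4 °C; then NaBH4, EtOH, 0 °C
Reagents that add atoms: nitrosobenzene O=Nc1ccccc1
Why: Proline enamine catalysis (α-aminoxylation): L-proline gives 2R products, so D-proline sets 2S (C7 of the target) under catalyst control, and in situ borohydride reduction prevents epimerisation.

Step 2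
Reactants: 3 (2S,3R)-3,7-dimethyl-2-[(phenylamino)oxy]oct-6-en-1-ol
Product: 4 (2S,3R)-3,7-dimethyloct-6-ene-1,2-diol
Conditions: Zn, AcOH/EtOH, rt
Reagents that add atoms: none
Why: Dissolving-metal reductive cleavage of the N–O bond leaves the alkene and both stereocentres untouched.

Step 3
Reactants: 4 (2S,3R)-3,7-dimethyloct-6-ene-1,2-diol
Product: 6 (2S)-2-[(2R)-6-methylhept-5-en-2-yl]oxirane, via primary tosylate 5 (not isolated)
Conditions: NaH (2.2 equiv), N-tosylimidazole (1.05 equiv), THF, 0 °C to rt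
Reagents that add atoms: none
Why: Selective sulfonylation of the primary hydroxyl then intramolecular Williamson closure by the secondary alkoxide; the C7–O bond is never broken, so configuration is retained.

Step 4
Reactants: 6 (2S)-2-[(2R)-6-methylhept-5-en-2-yl]oxirane
Product: 7 (5R,6R)-2,6,10-trimethylundeca-1,9-dien-5-ol
Conditions: CH2=C(CH3)CH2MgCl (1.5 equiv), CuI (10 mol%), THF, −30 to 0 °C
Reagents that add atoms: 2-methylallylmagnesium chloride CC(=C)C[Mg]Cl
Why: Copper-catalysed SN2 opening of the terminal epoxide at its CH2 carbon (C6) by a symmetrical allyl nucleophile; the C7 carbinol centre is untouched.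

Step 5
Reactants: 7 (5R,6R)-2,6,10-trimethylundeca-1,9-dien-5-ol
Product: 8 [(2R,5R)-2-methyl-5-[(2R)-6-methylhept-5-en-2-yl]oxolan-2-yl]methanol
Conditions: Re2O7 (1.5 equiv), 2,6-lutidine (3 equiv), CH2Cl2, rt; then aq. NaOH/H2O2
Reagents that add atoms: dirhenium heptoxide O=[Re](=O)(=O)O[Re](=O)(=O)=O
Why: Perrhenate-mediated syn-oxidative cyclisation of a 5-hydroxyalkene: the C7 perrhenate ester adds across the proximal 1,1-disubstituted alkene (five-ring closure outruns six-ring closure onto the remote alkene) through a chair-like transition state with the C7 side chain pseudo-equatorial, giving the 2,5-trans oxolane (C4 R).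

Step 6
Reactants: 8 [(2R,5R)-2-methyl-5-[(2R)-6-methylhept-5-en-2-yl]oxolan-2-yl]methanol
Product: 9 (2R,5R)-2-methyl-5-[(2R)-6-methylhept-5-en-2-yl]oxolane-2-carbaldehyde
Conditions: TEMPO (10 mol%), PhI(OAc)2 (1.2 equiv), CH2Cl2, rt
Reagents that add atoms: none
Why: Oxoammonium (TEMPO) oxidation of the primary alcohol; the aldehyde has no α-hydrogen, so C4 cannot epimerise.

Step 7
Reactants: 9 (2R,5R)-2-methyl-5-[(2R)-6-methylhept-5-en-2-yl]oxolane-2-carbaldehyde
Product: 10 (1R,2S)-2-(methoxymethoxy)-1-[(2R,5R)-2-methyl-5-[(2R)-6-methylhept-5-en-2-yl]oxolan-2-yl]but-3-en-1-ol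
Conditions: CH2=CHCH2OCH2OCH3, s-BuLi, THF, −78 °C; (+)-Ipc2BOMe; BF3·OEt2; then 9, −78 °C to rt; NaOH, H2O2
Reagents that add atoms: [(Z)-3-(methoxymethoxy)prop-2-en-1-yl]bis(isopinocampheyl)borane COCO/C=C\CB([C@H]1C[C@H]2C[C@@H]([C@@H]1C)C2(C)C)[C@H]1C[C@H]2C[C@@H]([C@@H]1C)C2(C)C
Why: Brown γ-alkoxyallylboration through a closed chair transition state: the Z reagent gives the syn 1,2-diol monoether and the isopinocampheyl groups derived from (−)-α-pinene direct attack to the Re face of the aldehyde, setting C3 (R) and C2 (S) under reagent control.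

Step 8
Reactants: 10 (1R,2S)-2-(methoxymethoxy)-1-[(2R,5R)-2-methyl-5-[(2R)-6-methylhept-5-en-2-yl]oxolan-2-yl]but-3-en-1-ol
Product: 11 methyl (2E,4S,5R)-5-hydroxy-4-(methoxymethoxy)-5-[(2R,5R)-2-methyl-5-[(2R)-6-methylhept-5-en-2-yl]oxolan-2-yl]pent-2-enoate
Conditions: methyl acrylate (10 equiv), second-generation Hoveyda–Grubbs catalyst RuCl2(H2IMes)(=CH-C6H4-2-OiPr) (5 mol%), CH2Cl2, 40 °C
Reagents that add atoms: methyl acrylate C=CC(=O)OC
Why: Olefin cross-metathesis of the terminal alkene with an acrylate gives the E enoate, while the trisubstituted alkene is inert.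

Step 9
Reactants: 11 methyl (2E,4S,5R)-5-hydroxy-4-(methoxymethoxy)-5-[(2R,5R)-2-methyl-5-[(2R)-6-methylhept-5-en-2-yl]oxolan-2-yl]pent-2-enoate
Product: 12 methyl (3S,4S,5R)-5-hydroxy-4-(methoxymethoxy)-5-[(2R,5R)-2-methyl-5-[(2R)-6-methylhept-5-en-2-yl]oxolan-2-yl]-3-(nitromethyl)pentanoate
Conditions: CH3NO2 (20 equiv), Bu4NF·3H2O (0.3 equiv), THF, 0 °C to rt
Reagents that add atoms: nitromethane C[N+](=O)[O-]
Why: Nitro-Michael addition to a γ-alkoxy enoate: with the C2–H eclipsing the alkene, the nitronate attacks anti to the bulky C3 substituent, giving the syn adduct (C1) that corresponds to the cis-lactone.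

Step 10
Reactants: 12 methyl (3S,4S,5R)-5-hydroxy-4-(methoxymethoxy)-5-[(2R,5R)-2-methyl-5-[(2R)-6-methylhept-5-en-2-yl]oxolan-2-yl]-3-(nitromethyl)pentanoate
Product: 14 (4S,5S)-5-[(R)-hydroxy[(2R,5R)-2-methyl-5-[(2R)-6-methylhept-5-en-2-yl]oxolan-2-yl]methyl]-4-(nitromethyl)oxolan-2-one, via dihydroxy ester 13 (not isolated)
Conditions: conc. HCl (cat.), MeOH, 40 °C; then PPTS (cat.), toluene, 60 °C
Reagents that add atoms: none
Why: Acid-catalysed acetal exchange frees the C2 hydroxyl, which closes the five-membered lactone in preference to the six-membered alternative through the hindered C3 hydroxyl; no stereocentre is touched.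

Step 11
Reactants: 14 (4S,5S)-5-[(R)-hydroxy[(2R,5R)-2-methyl-5-[(2R)-6-methylhept-5-en-2-yl]oxolan-2-yl]methyl]-4-(nitromethyl)oxolan-2-one
Product: 16 (3R,4S,5S)-5-[(R)-hydroxy[(2R,5R)-2-methyl-5-[(2R)-6-methylhept-5-en-2-yl]oxolan-2-yl]methyl]-3-methyl-4-(nitromethyl)oxolan-2-one, via trilithium salt 15 (not isolated)
Conditions: LiN(iPr)2 (3.3 equiv), THF/DMPU, −78 °C; CH3I (1.2 equiv), −78 to −50 °C; AcOH
Reagents that add atoms: iodomethane CI
Why: Polyanion alkylation: the lactone enolate is the most basic and most nucleophilic site and is methylated anti to the adjacent C1 substituent, setting C15 with the methyl trans to the nitromethyl group.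

Step 12
Reactants: 16 (3R,4S,5S)-5-[(R)-hydroxy[(2R,5R)-2-methyl-5-[(2R)-6-methylhept-5-en-2-yl]oxolan-2-yl]methyl]-3-methyl-4-(nitromethyl)oxolan-2-one
Product: 17 (3R,4S,5S)-5-[(R)-hydroxy[(2R,5R)-5-[(2R,5E)-7-hydroxy-6-methylhept-5-en-2-yl]-2-methyloxolan-2-yl]methyl]-3-methyl-4-(nitromethyl)oxolan-2-one
Conditions: SeO2 (0.3 equiv), t-BuOOH (3 equiv), salicylic acid (10 mol%), CH2Cl2, rt
Reagents that add atoms: selenium dioxide O=[Se]=O (catalytic oxygen carrier); tert-butyl hydroperoxide CC(C)(C)OO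
Why: SeO2 allylic oxidation (ene reaction then [2,3]-sigmatropic shift) is selective for the E-methyl group of the electron-rich trisubstituted alkene, so C13 is hydroxylated with the 11E geometry fixed.

Step 13
Reactants: 17 (3R,4S,5S)-5-[(R)-hydroxy[(2R,5R)-5-[(2R,5E)-7-hydroxy-6-methylhept-5-en-2-yl]-2-methyloxolan-2-yl]methyl]-3-methyl-4-(nitromethyl)oxolan-2-one
Product: 18 (2E,6R)-6-[(2R,5R)-5-[(R)-hydroxy[(2S,3S,4R)-4-methyl-3-(nitromethyl)-5-oxooxolan-2-yl]methyl]-5-methyloxolan-2-yl]-2-methylhept-2-en-1-yl methyl carbonate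
Conditions: ClCO2Me (1.3 equiv), pyridine, CH2Cl2, 0 °C
Reagents that add atoms: methyl chloroformate COC(=O)Cl
Why: Acylation of the unhindered primary allylic alcohol; the C3 hydroxyl next to the quaternary C4 does not react.

Step 14
Reactants: 18 (2E,6R)-6-[(2R,5R)-5-[(R)-hydroxy[(2S,3S,4R)-4-methyl-3-(nitromethyl)-5-oxooxolan-2-yl]methyl]-5-methyloxolan-2-yl]-2-methylhept-2-en-1-yl methyl carbonate
Product: 19 macrocyclic nitro lactone (target skeleton with H and NO2 on C14 in place of the ketone oxygen; C14 epimers)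
Conditions: Pd2(dba)3·CHCl3 (5 mol%), dppe (12 mol%), THF, 0.002 M (syringe pump), 65 °C
Reagents that add atoms: none
Why: Proposed new method: ionisation of the allyl carbonate by zerovalent palladium releases methoxide, which deprotonates the primary nitroalkane (by far the most acidic site), and the soft nitronate carbon attacks the unsubstituted terminus (C13) of the π-allyl complex faster than syn–anti isomerisation, closing the 14-membered ring with the E alkene kept; the closest known reactions are the Tsuji–Trost C-allylation of nitroalkanes with allylic carbonates under neutral conditions and palladium π-allyl macrocyclisations of stabilised carbanions.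

Step 15
Reactants: 19 macrocyclic nitro lactone
Product: 21 CNP0386136.3 (1R,2S,3R,4R,7R,8R,11E,15R)-4,7-epoxy-3-hydroxy-14-oxocembr-11-en-16,2-olide, via potassium nitronate 20 (not isolated)
Conditions: KOtBu (1.05 equiv), THF, 0 °C; then TiCl3 (aq., 4 equiv), NH4OAc buffer (pH 5–6), 0 °C to rt
Reagents that add atoms: water O
Why: Nef reaction in its titanium trichloride form: the nitronate is reduced by trivalent titanium to the imine, which hydrolyses in the buffered medium to the C14 ketone without base, so the β-acyloxy ketone and the C1/C15 centres are not exposed to elimination or epimerisation.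

## Compound list

1 | (R)-citronellal, (3R)-3,7-dimethyloct-6-enal | CC(C)=CCC[C@@H](C)CC=O | starting material
2 | (2S,3R)-3,7-dimethyl-2-[(phenylamino)oxy]oct-6-enal | CC(C)=CCC[C@@H](C)[C@H](ONc1ccccc1)C=O | intermediate
3 | (2S,3R)-3,7-dimethyl-2-[(phenylamino)oxy]oct-6-en-1-ol | CC(C)=CCC[C@@H](C)[C@H](ONc1ccccc1)CO | intermediate
4 | (2S,3R)-3,7-dimethyloct-6-ene-1,2-diol | CC(C)=CCC[C@@H](C)[C@H](O)CO | intermediate
5 | (2S,3R)-2-hydroxy-3,7-dimethyloct-6-en-1-yl 4-methylbenzenesulfonate | CC(C)=CCC[C@@H](C)[C@H](O)COS(=O)(=O)c1ccc(C)cc1 | intermediate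
6 | (2S)-2-[(2R)-6-methylhept-5-en-2-yl]oxirane | CC(C)=CCC[C@@H](C)[C@H]1CO1 | intermediate
7 | (5R,6R)-2,6,10-trimethylundeca-1,9-dien-5-ol | CC(C)=CCC[C@@H](C)[C@H](O)CCC(C)=C | intermediate
8 | [(2R,5R)-2-methyl-5-[(2R)-6-methylhept-5-en-2-yl]oxolan-2-yl]methanol | CC(C)=CCC[C@@H](C)[C@H]1CC[C@@](C)(O1)CO | intermediate
9 | (2R,5R)-2-methyl-5-[(2R)-6-methylhept-5-en-2-yl]oxolane-2-carbaldehyde | CC(C)=CCC[C@@H](C)[C@H]1CC[C@@](C)(O1)C=O | intermediate
10 | (1R,2S)-2-(methoxymethoxy)-1-[(2R,5R)-2-methyl-5-[(2R)-6-methylhept-5-en-2-yl]oxolan-2-yl]but-3-en-1-ol | CC(C)=CCC[C@@H](C)[C@H]1CC[C@@](C)(O1)[C@H](O)[C@@H](OCOC)C=C | intermediate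
11 | methyl (2E,4S,5R)-5-hydroxy-4-(methoxymethoxy)-5-[(2R,5R)-2-methyl-5-[(2R)-6-methylhept-5-en-2-yl]oxolan-2-yl]pent-2-enoate | CC(C)=CCC[C@@H](C)[C@H]1CC[C@@](C)(O1)[C@H](O)[C@@H](OCOC)/C=C/C(=O)OC | intermediate
12 | methyl (3S,4S,5R)-5-hydroxy-4-(methoxymethoxy)-5-[(2R,5R)-2-methyl-5-[(2R)-6-methylhept-5-en-2-yl]oxolan-2-yl]-3-(nitromethyl)pentanoate | CC(C)=CCC[C@@H](C)[C@H]1CC[C@@](C)(O1)[C@H](O)[C@@H](OCOC)[C@H](C[N+](=O)[O-])CC(=O)OC | intermediate
13 | methyl (3S,4S,5R)-4,5-dihydroxy-5-[(2R,5R)-2-methyl-5-[(2R)-6-methylhept-5-en-2-yl]oxolan-2-yl]-3-(nitromethyl)pentanoate | CC(C)=CCC[C@@H](C)[C@H]1CC[C@@](C)(O1)[C@H](O)[C@@H](O)[C@H](C[N+](=O)[O-])CC(=O)OC | intermediate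
14 | (4S,5S)-5-[(R)-hydroxy[(2R,5R)-2-methyl-5-[(2R)-6-methylhept-5-en-2-yl]oxolan-2-yl]methyl]-4-(nitromethyl)oxolan-2-one | CC(C)=CCC[C@@H](C)[C@H]1CC[C@@](C)(O1)[C@H](O)[C@H]1OC(=O)C[C@H]1C[N+](=O)[O-] | intermediate
15 | trilithium salt of 14 (C3 alkoxide, lactone enolate, nitronate) | [Li+].[Li+].[Li+].CC(C)=CCC[C@@H](C)[C@H]1CC[C@@](C)(O1)[C@H]([O-])[C@H]1OC([O-])=C[C@H]1C=[N+]([O-])[O-] | intermediate
16 | (3R,4S,5S)-5-[(R)-hydroxy[(2R,5R)-2-methyl-5-[(2R)-6-methylhept-5-en-2-yl]oxolan-2-yl]methyl]-3-methyl-4-(nitromethyl)oxolan-2-one | CC(C)=CCC[C@@H](C)[C@H]1CC[C@@](C)(O1)[C@H](O)[C@H]1OC(=O)[C@H](C)[C@H]1C[N+](=O)[O-] | intermediate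
17 | (3R,4S,5S)-5-[(R)-hydroxy[(2R,5R)-5-[(2R,5E)-7-hydroxy-6-methylhept-5-en-2-yl]-2-methyloxolan-2-yl]methyl]-3-methyl-4-(nitromethyl)oxolan-2-one | OC/C(C)=C/CC[C@@H](C)[C@H]1CC[C@@](C)(O1)[C@H](O)[C@H]1OC(=O)[C@H](C)[C@H]1C[N+](=O)[O-] | intermediate
18 | (2E,6R)-6-[(2R,5R)-5-[(R)-hydroxy[(2S,3S,4R)-4-methyl-3-(nitromethyl)-5-oxooxolan-2-yl]methyl]-5-methyloxolan-2-yl]-2-methylhept-2-en-1-yl methyl carbonate | COC(=O)OC/C(C)=C/CC[C@@H](C)[C@H]1CC[C@@](C)(O1)[C@H](O)[C@H]1OC(=O)[C@H](C)[C@H]1C[N+](=O)[O-] | intermediate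
19 | macrocyclic nitro lactone: (1S,2S,3R,4R,7R,8R,11E,15R)-4,7-epoxy-3-hydroxy-14-nitrocembr-11-en-16,2-olide, C14 epimers | C/C1=C\CC[C@@H](C)[C@H]2CC[C@@](C)(O2)[C@H](O)[C@H]2OC(=O)[C@H](C)[C@H]2C([N+](=O)[O-])C1 | intermediate
20 | potassium nitronate of 19 | [K+].C/C1=C\CC[C@@H](C)[C@H]2CC[C@@](C)(O2)[C@H](O)[C@H]2OC(=O)[C@H](C)[C@H]2C(C1)=[N+]([O-])[O-] | intermediate
21 | CNP0386136.3, (1R,2S,3R,4R,7R,8R,11E,15R)-4,7-epoxy-3-hydroxy-14-oxocembr-11-en-16,2-olide | C/C1=C\CC[C@@H](C)[C@H]2CC[C@@](C)(O2)[C@H](O)[C@H]2OC(=O)[C@H](C)[C@H]2C(=O)C1 | target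

## Step count and risks

Total step count: 15. Longest linear sequence: 15 steps from (R)-citronellal.

Three steps most likely to fail:

Step 14 (palladium ring closure with a nitronate). The risks are oligomerisation, O-allylation and loss of the E geometry. The fallback closes the ring by conjugate addition instead, forming C14–C1. It sets out from 11. SeO2/t-BuOOH gives the allylic alcohol F1, and ClCO2Me/pyridine gives the methyl carbonate F2. Pd2(dba)3·CHCl3/PPh3 with nitromethane as co-solvent gives the chain-extended primary nitro compound F3. Bu4NF·3H2O in THF at 0.002 M then closes the 14-membered ring by intramolecular nitro-Michael addition to the enoate, giving the macrocyclic ester F4. HCl/MeOH then PPTS gives the macrocyclic lactone lacking the C15 methyl F5. Methylation with LiN(iPr)2/CH3I comes back to the route at 19.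

Step 9 (facial selectivity of the nitromethane addition). The syn preference is substrate-controlled and is the least certain stereochemical call in the route. The fallback puts C1 under catalyst control. It sets out from 10. Cross-metathesis with acrolein gives the enal F6. Nitromethane addition under iminium catalysis, using the enantiomer of diphenylprolinol trimethylsilyl ether that delivers the 3S centre, gives the nitro aldehyde F7. NaClO2/NaH2PO4/2-methyl-2-butene gives the carboxylic acid F8. HCl/MeOH then PPTS removes the acetal and lactonises, returning to the route at 14.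

Step 11 (methylation of a trianion next to a nitronate). The risks are nitronate alkylation and incomplete enolisation. The fallback carries the methyl group in from the metathesis partner. It sets out from 10. Cross-metathesis with methyl methacrylate gives the trisubstituted enoate F9. Nitromethane/DBU addition, where allylic 1,3-strain now fixes the reactive conformer, gives the adduct F10 as C15 epimers. HCl/MeOH then PPTS gives the lactone F11 as C15 epimers. DBU in toluene at 80 °C equilibrates C15 to the isomer with the methyl trans to the nitromethyl group, returning to the route at 16.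

Further compounds

F1 | step 14 | methyl (2E,4S,5R)-5-hydroxy-5-[(2R,5R)-5-[(2R,5E)-7-hydroxy-6-methylhept-5-en-2-yl]-2-methyloxolan-2-yl]-4-(methoxymethoxy)pent-2-enoate | OC/C(C)=C/CC[C@@H](C)[C@H]1CC[C@@](C)(O1)[C@H](O)[C@@H](OCOC)/C=C/C(=O)OC
F2 | step 14 | methyl carbonate of F1 at the primary allylic hydroxyl | COC(=O)OC/C(C)=C/CC[C@@H](C)[C@H]1CC[C@@](C)(O1)[C@H](O)[C@@H](OCOC)/C=C/C(=O)OC
F3 | step 14 | methyl (2E,4S,5R)-5-hydroxy-4-(methoxymethoxy)-5-[(2R,5R)-2-methyl-5-[(2R,5E)-6-methyl-8-nitrooct-5-en-2-yl]oxolan-2-yl]pent-2-enoate | [O-][N+](=O)CC/C(C)=C/CC[C@@H](C)[C@H]1CC[C@@](C)(O1)[C@H](O)[C@@H](OCOC)/C=C/C(=O)OC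
F4 | step 14 | macrocyclic ester: 14-membered ring closed C14–C1, C1 bearing CH2CO2CH3, C2 bearing OCH2OCH3, C14 bearing NO2 (C14 epimers) | C/C1=C\CC[C@@H](C)[C@H]2CC[C@@](C)(O2)[C@H](O)[C@@H](OCOC)[C@@H](CC(=O)OC)C([N+](=O)[O-])C1
F5 | step 14 | macrocyclic nitro lactone lacking the C15 methyl (C14 epimers) | C/C1=C\CC[C@@H](C)[C@H]2CC[C@@](C)(O2)[C@H](O)[C@H]2OC(=O)C[C@H]2C([N+](=O)[O-])C1
F6 | step 9 | (2E,4S,5R)-5-hydroxy-4-(methoxymethoxy)-5-[(2R,5R)-2-methyl-5-[(2R)-6-methylhept-5-en-2-yl]oxolan-2-yl]pent-2-enal | CC(C)=CCC[C@@H](C)[C@H]1CC[C@@](C)(O1)[C@H](O)[C@@H](OCOC)/C=C/C=O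
F7 | step 9 | (3S,4S,5R)-5-hydroxy-4-(methoxymethoxy)-5-[(2R,5R)-2-methyl-5-[(2R)-6-methylhept-5-en-2-yl]oxolan-2-yl]-3-(nitromethyl)pentanal | CC(C)=CCC[C@@H](C)[C@H]1CC[C@@](C)(O1)[C@H](O)[C@@H](OCOC)[C@H](C[N+](=O)[O-])CC=O
F8 | step 9 | (3S,4S,5R)-5-hydroxy-4-(methoxymethoxy)-5-[(2R,5R)-2-methyl-5-[(2R)-6-methylhept-5-en-2-yl]oxolan-2-yl]-3-(nitromethyl)pentanoic acid | CC(C)=CCC[C@@H](C)[C@H]1CC[C@@](C)(O1)[C@H](O)[C@@H](OCOC)[C@H](C[N+](=O)[O-])CC(=O)O
F9 | step 11 | methyl (2E,4S,5R)-5-hydroxy-4-(methoxymethoxy)-2-methyl-5-[(2R,5R)-2-methyl-5-[(2R)-6-methylhept-5-en-2-yl]oxolan-2-yl]pent-2-enoate | CC(C)=CCC[C@@H](C)[C@H]1CC[C@@](C)(O1)[C@H](O)[C@@H](OCOC)/C=C(\C)C(=O)OC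
F10 | step 11 | methyl (3S,4S,5R)-5-hydroxy-4-(methoxymethoxy)-2-methyl-5-[(2R,5R)-2-methyl-5-[(2R)-6-methylhept-5-en-2-yl]oxolan-2-yl]-3-(nitromethyl)pentanoate (C2 epimers) | CC(C)=CCC[C@@H](C)[C@H]1CC[C@@](C)(O1)[C@H](O)[C@@H](OCOC)[C@H](C[N+](=O)[O-])C(C)C(=O)OC
F11 | step 11 | (4S,5S)-5-[(R)-hydroxy[(2R,5R)-2-methyl-5-[(2R)-6-methylhept-5-en-2-yl]oxolan-2-yl]methyl]-3-methyl-4-(nitromethyl)oxolan-2-one (C3 epimers) | CC(C)=CCC[C@@H](C)[C@H]1CC[C@@](C)(O1)[C@H](O)[C@H]1OC(=O)C(C)[C@H]1C[N+](=O)[O-]
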